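**Retrosynthetic overview**
1. Target 12 ⇒ global MOM removal from the tris‑MOM chalcone 11.
2. 11 ⇒ aryl–C(=O) disconnection (not the Claisen–Schmidt Cα=Cβ disconnection): the C6‑aryllithium of diprenyl resorcinol bis‑MOM ether 6 plus the (E)‑cinnamoyl Weinreb amide 10, whose E‑alkene is preset by an HWE reaction.
3. 6 ⇒ two earlier directed ortho‑metalation (DoM)/prenylation rounds on 1,3‑bis(MOMO)benzene 3 (C2, then C4). Three successive DoMs walk around one resorcinol ring and fix all regiochemistry.
4. No ring is formed: both benzene rings are purchased (resorcinol, 4‑hydroxybenzaldehyde).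

Assumption: the target has no stereocentre, so "single enantiomer" is taken to mean the single (E)‑alkene isomer.

**Step 1**
Reactants: 1 resorcinol; 2 chloromethyl methyl ether (MOMCl)
Product: 3 1,3‑bis(methoxymethoxy)benzene
Conditions: MOMCl (2.5 eq), i‑Pr2NEt (3 eq), CH2Cl2, 0 °C → rt
Reagents that add atoms: MOMCl, COCCl
Why: Simple O‑alkylation of both phenols (MOM acetal formation); the OMOM groups are the directing groups for all three later lithiations.

**Step 2**
Reactants: 3 1,3‑bis(methoxymethoxy)benzene; 4 prenyl bromide (1‑bromo‑3‑methylbut‑2‑ene)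
Product: 5 1,3‑bis(methoxymethoxy)‑2‑(3‑methylbut‑2‑en‑1‑yl)benzene
Conditions: n‑BuLi (1.1 eq), THF, 0 °C → rt, 1 h; CuI (10 mol %), then 4 (1.2 eq), −40 °C → rt
Reagents that add atoms: prenyl bromide, CC(C)=CCBr
Why: Directed ortho‑metalation occurs only at C2–H, which is flanked by two OMOM groups; Cu‑assisted SN2 allylation at the unhindered CH2 terminus gives the linear prenyl group.

**Step 3**
Reactants: 5; 4 prenyl bromide
Product: 6 1,3‑bis(methoxymethoxy)‑2,4‑bis(3‑methylbut‑2‑en‑1‑yl)benzene
Conditions: n‑BuLi/TMEDA (1.3 eq each), THF, −10 → 0 °C, 1.5 h; CuI (10 mol %), then 4 (1.3 eq), −40 °C → rt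
Reagents that add atoms: prenyl bromide, CC(C)=CCBr
Why: Second DoM at C4 (C4 and C6 are the only remaining ortho sites and are equivalent); OMOM‑complexed ring deprotonation is kinetically preferred over lateral deprotonation of the twisted, doubly flanked prenyl CH2, and the same SN2 allylation follows.

**Step 4**
Reactants: 7 4‑hydroxybenzaldehyde; 2 MOMCl
Product: 8 4‑(methoxymethoxy)benzaldehyde
Conditions: MOMCl (1.3 eq), i‑Pr2NEt (1.5 eq), CH2Cl2, 0 °C → rt
Reagents that add atoms: MOMCl, COCCl
Why: Phenol MOM protection, so the B‑ring OH does not quench the aryllithium in Step 6 and all three protecting groups come off together.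

**Step 5**
Reactants: 8; 9 diethyl [2‑(methoxy(methyl)amino)‑2‑oxoethyl]phosphonate
Product: 10 (E)‑N‑methoxy‑N‑methyl‑3‑[4‑(methoxymethoxy)phenyl]prop‑2‑enamide
Conditions: NaH (1.2 eq), 9 (1.15 eq), THF, 0 °C → rt
Reagents that add atoms: phosphonate 9, CCOP(=O)(CC(=O)N(C)OC)OCC
Why: Horner–Wadsworth–Emmons olefination with a stabilised phosphonate is strongly E‑selective; this sets the only stereo‑element of the target.

**Step 6**
Reactants: 6; 10
Product: 11 (E)‑1‑[2,4‑bis(methoxymethoxy)‑3,5‑bis(3‑methylbut‑2‑en‑1‑yl)phenyl]‑3‑[4‑(methoxymethoxy)phenyl]prop‑2‑en‑1‑one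
Conditions: 6 (1.15 eq), n‑BuLi/TMEDA (1.1 eq), THF, 0 °C, 1.5 h; then 10 (1.0 eq), −78 → −20 °C; sat. aq NH4Cl quench
Reagents that add atoms: Weinreb amide 10, COCOc1ccc(/C=C/C(=O)N(C)OC)cc1
Why: Third DoM at C6, the last position ortho to an OMOM, followed by Weinreb ketone synthesis; the hard aryllithium adds 1,2 and the N‑OMe chelate stops over‑addition, so the chalcone enone is released only on quench with the E‑alkene untouched.

**Step 7**
Reactants: 11
Product: 12 (E)‑1‑[2,4‑dihydroxy‑3,5‑bis(3‑methylbut‑2‑en‑1‑yl)phenyl]‑3‑(4‑hydroxyphenyl)prop‑2‑en‑1‑one (target)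
Conditions: 3 M aq HCl/MeOH (1:5), rt → 40 °C, in the dark, stopped at full conversion; NaHCO3 work‑up
Reagents that add atoms: none
Why: Acid‑catalysed acetal hydrolysis removes all three aryl MOM ethers; dilute acid and short reaction time are chosen to avoid chroman formation from the ortho‑prenyl phenols and flavanone closure, and the E‑enone is the thermodynamic isomer.

**Compound list**
1 | resorcinol | Oc1cccc(O)c1 | starting material
2 | chloromethyl methyl ether (MOMCl) | COCCl | starting material
3 | 1,3‑bis(methoxymethoxy)benzene | COCOc1cccc(OCOC)c1 | intermediate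
4 | prenyl bromide (1‑bromo‑3‑methylbut‑2‑ene) | CC(C)=CCBr | starting material
5 | 1,3‑bis(methoxymethoxy)‑2‑(3‑methylbut‑2‑en‑1‑yl)benzene | COCOc1cccc(OCOC)c1CC=C(C)C | intermediate
6 | 1,3‑bis(methoxymethoxy)‑2,4‑bis(3‑methylbut‑2‑en‑1‑yl)benzene | COCOc1ccc(CC=C(C)C)c(OCOC)c1CC=C(C)C | intermediate
7 | 4‑hydroxybenzaldehyde | O=Cc1ccc(O)cc1 | starting material
8 | 4‑(methoxymethoxy)benzaldehyde | COCOc1ccc(C=O)cc1 | intermediate
9 | diethyl [2‑(methoxy(methyl)amino)‑2‑oxoethyl]phosphonate | CCOP(=O)(CC(=O)N(C)OC)OCC | starting material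
10 | (E)‑N‑methoxy‑N‑methyl‑3‑[4‑(methoxymethoxy)phenyl]prop‑2‑enamide | COCOc1ccc(/C=C/C(=O)N(C)OC)cc1 | intermediate
11 | (E)‑1‑[2,4‑bis(methoxymethoxy)‑3,5‑diprenylphenyl]‑3‑[4‑(methoxymethoxy)phenyl]prop‑2‑en‑1‑one | COCOc1ccc(/C=C/C(=O)c2cc(CC=C(C)C)c(OCOC)c(CC=C(C)C)c2OCOC)cc1 | intermediate
12 | (E)‑1‑[2,4‑dihydroxy‑3,5‑diprenylphenyl]‑3‑(4‑hydroxyphenyl)prop‑2‑en‑1‑one | CC(C)=CCc1cc(C(=O)/C=C/c2ccc(O)cc2)c(O)c(CC=C(C)C)c1O | target

**Total step count:** 7
**Longest linear sequence:** 5 (Steps 1 → 2 → 3 → 6 → 7); Steps 4–5 form the convergent branch.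

**Three steps most likely to fail, with fallbacks**
1. Step 6 (acylation of the hindered, electron‑rich aryllithium: possible 1,4‑addition or low conversion). Fallback: trap the C6‑aryllithium with DMF to give the benzaldehyde, add the lithium acetylide of 1‑ethynyl‑4‑(methoxymethoxy)benzene, and convert the propargylic alcohol to the E‑enone by Meyer–Schuster rearrangement.
2. Step 3 (first lithiation with a prenyl group present: lateral benzylic/allylic deprotonation, which would also affect Step 6). Fallback: switch from C–H deprotonation to halogen–metal exchange. Start from 2,4,6‑tribromoresorcinol bis‑MOM ether and run three sequential Br→Li exchanges at −78 °C (C2 first, then C4, then C6) with the same electrophiles; exchange is much faster than any deprotonation.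
3. Step 7 (acidic MOM removal next to two prenyl groups and a 2'‑hydroxychalcone: chroman or flavanone formation). Fallback: redesign the protecting groups. Carry the three phenols as SEM ethers, which are equally good DoM directors, and remove them at the end with fluoride (TBAF) under non‑acidic conditions.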